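**Plan**

- Retrosynthesis: the ArCH2–C1' bond is cut first, giving a flavone-6-ylmethyl cation (ortho-quinone methide) and a cyclic allylsilane. The carbocycle is then cut at C5'–C6' and C1'–C2' (Robinson annulation) to isobutyraldehyde and a β-silylated vinyl ketone. The flavone is luteolin.
- Enabling feature: with C3' read as a ketone, its α-carbon C2' is bonded to C1', and its other side runs through C4'H2–C5'H2 to the quaternary C6'Me2. This is a Michael/aldol pattern in which C6' and C1' are the α-carbon and the formyl carbon of isobutyraldehyde. The exocyclic CH2 on C2' is carried as CH2SiMe3.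
- Forward order: steps 1–2 make the vinyl ketone; step 3 builds the cyclohexane ring as an enone that is also an allylsilane; steps 4–5 reduce and protect. Steps 6–8 convert luteolin (rings A, B and C kept intact) into the 6-hydroxymethyl flavone. Step 9 joins the fragments and moves the C=C to the exocyclic position; step 10 removes all silyl groups.
- Stereochemistry: C3' (S) comes from the CBS reduction of the annulation enone (reagent control). C1' (S) comes from 1,3-induction in step 9, where the electrophile should enter anti to the C3' silyloxy group.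
- Helpers: the ketone oxidation level at C3' (removed in step 4) and the SiMe3 group (removed in step 9).

Key step: step 3

Remark on the chemistry: primed locants denote the cyclohexane ring of the target (C1' carries the flavone CH2, C2' the exocyclic methylene, C3' the hydroxyl, C6' the two methyls). The facial sense of the CBS reduction is assumed from the usual model, with the α-substituted alkenyl carbon as the large ketone substituent.

**Route**

Step 1
Reactants: 1 3-(trimethylsilyl)propanoic acid
Product: 3 N-methoxy-N-methyl-3-(trimethylsilyl)propanamide, via acyl imidazolide 2 (not isolated)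
Conditions: 1,1'-carbonyldiimidazole (1.1 equiv), CH2Cl2, rt; then MeNH(OMe)·HCl (1.2 equiv), rt
Reagents that add atoms: N,O-dimethylhydroxylamine hydrochloride, CNOC.Cl
Why: Activation of the acid as its acyl imidazolide followed by acyl transfer to the hydroxylamine is a standard Weinreb amide formation, and no stereocentre is involved.

Step 2
Reactants: 3 N-methoxy-N-methyl-3-(trimethylsilyl)propanamide
Product: 4 5-(trimethylsilyl)pent-1-en-3-one
Conditions: CH2=CHMgBr (1.5 equiv), THF, 0 °C; inverse quench into cold 1 M HCl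
Reagents that add atoms: vinylmagnesium bromide, C=C[Mg]Br
Why: In this Weinreb ketone synthesis the chelated tetrahedral adduct should stop at mono-addition, and the acidic inverse quench protonates the released amine so that it cannot add to the vinyl ketone.

Step 3
Reactants: 4 5-(trimethylsilyl)pent-1-en-3-one; 5 2-methylpropanal (isobutyraldehyde, 1.3 equiv)
Product: 8 4,4-dimethyl-2-[(trimethylsilyl)methyl]cyclohex-2-en-1-one, via keto aldehyde 6 (not isolated), via ketol 7 (not isolated)
Conditions: conc. H2SO4 (2 mol%), 50 °C; then toluene, reflux, Dean–Stark trap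
Reagents that add atoms: none
Why: In this acid-catalysed Robinson annulation the enol of 5 (its only α-hydrogen) adds in Michael fashion to vinyl ketone 4 and forms the C5'–C6' bond with the fully substituted carbon (keto aldehyde 6); the ketone enol on the CH2CH2SiMe3 side then adds to the aldehyde carbon and forms the C1'–C2' bond (ketol 7), and loss of water gives enone 8. The closest known reaction type is the acid-catalysed annulation of α-branched aldehydes with vinyl ketones that gives 4,4-dimethylcyclohex-2-en-1-one. The one ring is closed in the aldol step in a 6-(enolendo)-exo-trig mode. No stereocentre survives the step, because the two stereogenic carbons of ketol 7 become the sp2 carbons of the enone. The step needs chemoselectivity and aldol regioselectivity: the aldehyde of 6 has no α-hydrogen and so can only be the acceptor, and closure from the other ketone α-carbon would give a four-membered ring. Conjugative dehydration places the C=C between C1' and C2', which turns the CH2SiMe3 arm into an allylsilane, the masked exocyclic methylene of the target.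

Step 4
Reactants: 8 4,4-dimethyl-2-[(trimethylsilyl)methyl]cyclohex-2-en-1-one
Product: 9 (1S)-4,4-dimethyl-2-[(trimethylsilyl)methyl]cyclohex-2-en-1-ol
Conditions: (R)-2-methyl-CBS-oxazaborolidine (15 mol%), catecholborane (1.5 equiv), toluene, −78 °C; aq. NaOH work-up
Reagents that add atoms: none
Why: In this CBS reduction the oxazaborolidine–borane complex should bind the ketone with the alkenyl carbon as the large group and deliver hydride to one face, giving the (S)-carbinol at C3' under reagent control, while catecholborane avoids hydroboration of the alkene.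

Step 5
Reactants: 9 (1S)-4,4-dimethyl-2-[(trimethylsilyl)methyl]cyclohex-2-en-1-ol
Product: 10 tert-butyl{[(1S)-4,4-dimethyl-2-[(trimethylsilyl)methyl]cyclohex-2-en-1-yl]oxy}dimethylsilane
Conditions: TBSCl (1.3 equiv), imidazole, DMF, rt
Reagents that add atoms: tert-butyldimethylsilyl chloride, CC(C)(C)[Si](C)(C)Cl
Why: Standard silylation of the secondary allylic alcohol leaves the stereocentre untouched and supplies the bulky group that should steer step 9.

Step 6
Reactants: 11 luteolin
Product: 12 2-{3,4-bis[(tert-butyldimethylsilyl)oxy]phenyl}-7-[(tert-butyldimethylsilyl)oxy]-5-hydroxy-4H-chromen-4-one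
Conditions: TBSCl (3.3 equiv), imidazole, DMF, 0 °C → rt
Reagents that add atoms: tert-butyldimethylsilyl chloride, CC(C)(C)[Si](C)(C)Cl
Why: The three unchelated phenols should be silylated, while the 5-OH, hydrogen-bonded to the C4 carbonyl, should remain free.

Step 7
Reactants: 12 2-{3,4-bis[(tert-butyldimethylsilyl)oxy]phenyl}-7-[(tert-butyldimethylsilyl)oxy]-5-hydroxy-4H-chromen-4-one
Product: 13 2-{3,4-bis[(tert-butyldimethylsilyl)oxy]phenyl}-7-[(tert-butyldimethylsilyl)oxy]-5-hydroxy-6-iodo-4H-chromen-4-one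
Conditions: BnMe3N·ICl2 (1.05 equiv), CaCO3, CH2Cl2/MeOH, rt
Reagents that add atoms: benzyltrimethylammonium dichloroiodate, C[N+](C)(C)Cc1ccccc1.Cl[I-]Cl
Why: Electrophilic aromatic iodination of ring A should occur ortho to the free 5-OH, at C6, as is usual for 5-hydroxy-7-alkoxyflavones.

Step 8
Reactants: 13 2-{3,4-bis[(tert-butyldimethylsilyl)oxy]phenyl}-7-[(tert-butyldimethylsilyl)oxy]-5-hydroxy-6-iodo-4H-chromen-4-one
Product: 14 2-{3,4-bis[(tert-butyldimethylsilyl)oxy]phenyl}-7-[(tert-butyldimethylsilyl)oxy]-5-hydroxy-6-(hydroxymethyl)-4H-chromen-4-one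
Conditions: Bu3SnCH2OH (1.5 equiv), Pd(PPh3)4 (10 mol%), 1,4-dioxane, 90 °C
Reagents that add atoms: (tributylstannyl)methanol, CCCC[Sn](CCCC)(CCCC)CO
Why: Stille coupling of the aryl iodide with the hydroxymethylstannane should install the benzylic CH2OH under neutral conditions that the silyl ethers and the chromone tolerate.

Step 9
Reactants: 10 tert-butyl{[(1S)-4,4-dimethyl-2-[(trimethylsilyl)methyl]cyclohex-2-en-1-yl]oxy}dimethylsilane (2.0 equiv); 14 2-{3,4-bis[(tert-butyldimethylsilyl)oxy]phenyl}-7-[(tert-butyldimethylsilyl)oxy]-5-hydroxy-6-(hydroxymethyl)-4H-chromen-4-one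
Product: 16 2-{3,4-bis[(tert-butyldimethylsilyl)oxy]phenyl}-7-[(tert-butyldimethylsilyl)oxy]-6-{[(1S,3S)-3-[(tert-butyldimethylsilyl)oxy]-6,6-dimethyl-2-methylidenecyclohexyl]methyl}-5-hydroxy-4H-chromen-4-one, via ortho-quinone methide 15 (not isolated)
Conditions: TMSOTf (10 mol%), CH2Cl2, −78 → −30 °C; Et3N quench
Reagents that add atoms: none
Why: In this Hosomi–Sakurai-type SE2' benzylation the acid ionises the ortho-hydroxybenzyl alcohol to ortho-quinone methide 15 (reacting in its O-activated cationic form), which attacks C1' of the allylsilane; loss of the silyl group from the β-silyl cation gives the exocyclic methylene, and the bulky electrophile should enter axially on the face anti to the C3' silyloxy group to give the (1S,3S) trans isomer.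

Step 10
Reactants: 16 2-{3,4-bis[(tert-butyldimethylsilyl)oxy]phenyl}-7-[(tert-butyldimethylsilyl)oxy]-6-{[(1S,3S)-3-[(tert-butyldimethylsilyl)oxy]-6,6-dimethyl-2-methylidenecyclohexyl]methyl}-5-hydroxy-4H-chromen-4-one
Product: 17 target
Conditions: Bu4NF (6 equiv), AcOH (6 equiv), THF, 0 °C → rt, argon; aq. NH4Cl
Reagents that add atoms: none
Why: Fluoride should cleave the three aryl and the one secondary alkyl silyl ether, and the acetic acid buffer keeps the medium near neutral so that the polyphenol is not oxidised and no phenol adds to the exocyclic alkene; no stereocentre is touched.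

**Compound list**

1 | 3-(trimethylsilyl)propanoic acid | C[Si](C)(C)CCC(=O)O | starting material
2 | 1-[3-(trimethylsilyl)propanoyl]-1H-imidazole | C[Si](C)(C)CCC(=O)n1ccnc1 | intermediate
3 | N-methoxy-N-methyl-3-(trimethylsilyl)propanamide | C[Si](C)(C)CCC(=O)N(C)OC | intermediate
4 | 5-(trimethylsilyl)pent-1-en-3-one | C=CC(=O)CC[Si](C)(C)C | intermediate
5 | 2-methylpropanal (isobutyraldehyde) | CC(C)C=O | starting material
6 | 2,2-dimethyl-5-oxo-7-(trimethylsilyl)heptanal | O=CC(C)(C)CCC(=O)CC[Si](C)(C)C | intermediate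
7 | 3-hydroxy-4,4-dimethyl-2-[(trimethylsilyl)methyl]cyclohexan-1-one (diastereomer mixture) | O=C1CCC(C)(C)C(O)C1C[Si](C)(C)C | intermediate
8 | 4,4-dimethyl-2-[(trimethylsilyl)methyl]cyclohex-2-en-1-one | O=C1CCC(C)(C)C=C1C[Si](C)(C)C | intermediate
9 | (1S)-4,4-dimethyl-2-[(trimethylsilyl)methyl]cyclohex-2-en-1-ol | O[C@H]1CCC(C)(C)C=C1C[Si](C)(C)C | intermediate
10 | tert-butyl{[(1S)-4,4-dimethyl-2-[(trimethylsilyl)methyl]cyclohex-2-en-1-yl]oxy}dimethylsilane | CC(C)(C)[Si](C)(C)O[C@H]1CCC(C)(C)C=C1C[Si](C)(C)C | intermediate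
11 | luteolin, 2-(3,4-dihydroxyphenyl)-5,7-dihydroxy-4H-chromen-4-one | O=c1cc(-c2ccc(O)c(O)c2)oc2cc(O)cc(O)c12 | starting material
12 | 2-{3,4-bis[(tert-butyldimethylsilyl)oxy]phenyl}-7-[(tert-butyldimethylsilyl)oxy]-5-hydroxy-4H-chromen-4-one | O=c1cc(-c2ccc(O[Si](C)(C)C(C)(C)C)c(O[Si](C)(C)C(C)(C)C)c2)oc2cc(O[Si](C)(C)C(C)(C)C)cc(O)c12 | intermediate
13 | 2-{3,4-bis[(tert-butyldimethylsilyl)oxy]phenyl}-7-[(tert-butyldimethylsilyl)oxy]-5-hydroxy-6-iodo-4H-chromen-4-one | O=c1cc(-c2ccc(O[Si](C)(C)C(C)(C)C)c(O[Si](C)(C)C(C)(C)C)c2)oc2cc(O[Si](C)(C)C(C)(C)C)c(I)c(O)c12 | intermediate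
14 | 2-{3,4-bis[(tert-butyldimethylsilyl)oxy]phenyl}-7-[(tert-butyldimethylsilyl)oxy]-5-hydroxy-6-(hydroxymethyl)-4H-chromen-4-one | O=c1cc(-c2ccc(O[Si](C)(C)C(C)(C)C)c(O[Si](C)(C)C(C)(C)C)c2)oc2cc(O[Si](C)(C)C(C)(C)C)c(CO)c(O)c12 | intermediate
15 | 2-{3,4-bis[(tert-butyldimethylsilyl)oxy]phenyl}-7-[(tert-butyldimethylsilyl)oxy]-6-methylidene-4H-chromene-4,5(6H)-dione (ortho-quinone methide) | C=C1C(=O)C2=C(OC(=CC2=O)c2ccc(O[Si](C)(C)C(C)(C)C)c(O[Si](C)(C)C(C)(C)C)c2)C=C1O[Si](C)(C)C(C)(C)C | intermediate
16 | 2-{3,4-bis[(tert-butyldimethylsilyl)oxy]phenyl}-7-[(tert-butyldimethylsilyl)oxy]-6-{[(1S,3S)-3-[(tert-butyldimethylsilyl)oxy]-6,6-dimethyl-2-methylidenecyclohexyl]methyl}-5-hydroxy-4H-chromen-4-one | C=C1[C@@H](Cc2c(O[Si](C)(C)C(C)(C)C)cc3oc(-c4ccc(O[Si](C)(C)C(C)(C)C)c(O[Si](C)(C)C(C)(C)C)c4)cc(=O)c3c2O)C(C)(C)CC[C@@H]1O[Si](C)(C)C(C)(C)C | intermediate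
17 | 2-(3,4-dihydroxyphenyl)-5,7-dihydroxy-6-{[(1S,3S)-3-hydroxy-6,6-dimethyl-2-methylidenecyclohexyl]methyl}-4H-chromen-4-one | C=C1[C@@H](Cc2c(O)cc3oc(-c4ccc(O)c(O)c4)cc(=O)c3c2O)C(C)(C)CC[C@@H]1O | target

**Step count and risks**

Total step count: 10. Longest linear sequence: 7 steps (steps 1, 2, 3, 4, 5, 9, 10).

Steps most likely to fail:

1. Step 9. The benzylic cation may be consumed by Friedel–Crafts attack on ring A of a second flavone molecule or by oxygen nucleophiles, and the allylsilane may be protodesilylated, before C–C bond formation at the hindered C1' takes place. The fallback sets out from 10 (and 13) and returns at 17; it makes the hindered bond with the smallest electrophile and joins the aryl group by cross-coupling. SE2' hydroxymethylation of 10 with monomeric formaldehyde (paraformaldehyde, Me2AlCl, CH2Cl2, −78 °C) should give [(1S,3S)-3-[(tert-butyldimethylsilyl)oxy]-6,6-dimethyl-2-methylidenecyclohexyl]methanol F1. Iodination (I2, PPh3, imidazole) should give the iodide F2, and zinc insertion (Zn dust, LiCl, THF) the alkylzinc iodide F3. In parallel 13 is silylated at O5 (TBSOTf, 2,6-lutidine) to the tetrasilyl iodide F4. Negishi coupling of F3 with F4 (Pd2(dba)3, SPhos, THF, 50 °C) should give the pentasilyl ether F5, which the conditions of step 10 convert into 17.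

2. Step 8. Oxidative addition and transmetalation at the doubly ortho-substituted C6 may be slow, so that protodeiodination and decomposition of the stannane dominate. The fallback sets out from 12, returns at 14 and avoids palladium; it also makes step 7 unnecessary. A Mannich reaction ortho to the free 5-OH with Eschenmoser's salt (CH2=NMe2 iodide, Et3N, CH2Cl2) should give the 6-[(dimethylamino)methyl] compound F6. Quaternisation with MeI gives the trimethylammonium iodide F7. NaHCO3 in wet THF should eliminate the amine to ortho-quinone methide 15, which adds water to give 14.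

3. Step 3. The silylated vinyl ketone may polymerise or lose its silyl group by protodesilylation under hot acid before the annulation is complete. The fallback sets out from 5, returns at 8, keeps the same ring-forming event and brings the silicon in afterwards. The annulation of 5 with commercial but-3-en-2-one (cat. H2SO4, toluene, reflux) should give 4,4-dimethylcyclohex-2-en-1-one F8. α-Iodination (I2, pyridine, CH2Cl2) gives 2-iodo-4,4-dimethylcyclohex-2-en-1-one F9. Negishi coupling (Pd(PPh3)4, THF) with (trimethylsilyl)methylzinc chloride F10, made from Me3SiCH2MgCl and ZnCl2, should give 8.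

**Further compounds**

F1 | step 9 | [(1S,3S)-3-[(tert-butyldimethylsilyl)oxy]-6,6-dimethyl-2-methylidenecyclohexyl]methanol | C=C1[C@@H](CO)C(C)(C)CC[C@@H]1O[Si](C)(C)C(C)(C)C
F2 | step 9 | tert-butyl{[(1S,3S)-3-(iodomethyl)-4,4-dimethyl-2-methylidenecyclohexyl]oxy}dimethylsilane | C=C1[C@@H](CI)C(C)(C)CC[C@@H]1O[Si](C)(C)C(C)(C)C
F3 | step 9 | {[(1S,3S)-3-[(tert-butyldimethylsilyl)oxy]-6,6-dimethyl-2-methylidenecyclohexyl]methyl}zinc iodide | C=C1[C@@H](C[Zn]I)C(C)(C)CC[C@@H]1O[Si](C)(C)C(C)(C)C
F4 | step 9 | 2-{3,4-bis[(tert-butyldimethylsilyl)oxy]phenyl}-5,7-bis[(tert-butyldimethylsilyl)oxy]-6-iodo-4H-chromen-4-one | O=c1cc(-c2ccc(O[Si](C)(C)C(C)(C)C)c(O[Si](C)(C)C(C)(C)C)c2)oc2cc(O[Si](C)(C)C(C)(C)C)c(I)c(O[Si](C)(C)C(C)(C)C)c12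
F5 | step 9 | 2-{3,4-bis[(tert-butyldimethylsilyl)oxy]phenyl}-5,7-bis[(tert-butyldimethylsilyl)oxy]-6-{[(1S,3S)-3-[(tert-butyldimethylsilyl)oxy]-6,6-dimethyl-2-methylidenecyclohexyl]methyl}-4H-chromen-4-one | C=C1[C@@H](Cc2c(O[Si](C)(C)C(C)(C)C)cc3oc(-c4ccc(O[Si](C)(C)C(C)(C)C)c(O[Si](C)(C)C(C)(C)C)c4)cc(=O)c3c2O[Si](C)(C)C(C)(C)C)C(C)(C)CC[C@@H]1O[Si](C)(C)C(C)(C)C
F6 | step 8 | 2-{3,4-bis[(tert-butyldimethylsilyl)oxy]phenyl}-7-[(tert-butyldimethylsilyl)oxy]-6-[(dimethylamino)methyl]-5-hydroxy-4H-chromen-4-one | O=c1cc(-c2ccc(O[Si](C)(C)C(C)(C)C)c(O[Si](C)(C)C(C)(C)C)c2)oc2cc(O[Si](C)(C)C(C)(C)C)c(CN(C)C)c(O)c12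
F7 | step 8 | ({2-{3,4-bis[(tert-butyldimethylsilyl)oxy]phenyl}-7-[(tert-butyldimethylsilyl)oxy]-5-hydroxy-4-oxo-4H-chromen-6-yl}methyl)trimethylammonium iodide | O=c1cc(-c2ccc(O[Si](C)(C)C(C)(C)C)c(O[Si](C)(C)C(C)(C)C)c2)oc2cc(O[Si](C)(C)C(C)(C)C)c(C[N+](C)(C)C)c(O)c12.[I-]
F8 | step 3 | 4,4-dimethylcyclohex-2-en-1-one | O=C1C=CC(C)(C)CC1
F9 | step 3 | 2-iodo-4,4-dimethylcyclohex-2-en-1-one | O=C1CCC(C)(C)C=C1I
F10 | step 3 | (trimethylsilyl)methylzinc chloride | C[Si](C)(C)C[Zn]Cl
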